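(The runs were generated by integration with constants of no real substance; noise was put on by code.)

The pitfall in a curve that flattens is to read the plateau as the end of the reagents. In the birch run product creeps from 35.6% at 6.00 min to 44.5% at 15.0 min, yet 55.5% of the starting material is not in the product column. Larch and cedar bend too, so the working hypothesis is a catalyst that dies.

| setting | larch | birch | cedar | Thursday's | Wednesday's |
|---|---|---|---|---|---|
| starting material | 0.028 M | 0.044 M | 0.020 M | 0.020 M | 0.020 M |
| coupling partner | 0.050 M | 0.050 M | 0.025 M | 0.0500 M | 0.0500 M |
| free catalyst | 0.10 mM | 0.10 mM | 0.10 mM | 0.10 mM | 0.10 mM |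
| temperature | 80 °C | 102 °C | 80 °C | 110 °C | 70 °C |
| remark | run made earlier | run made earlier | run made earlier |  |  |
| time |  |  |  | 2.0 h | 2.0 h |

- larch (time / min: product / %): 4.00: 17.9; 8.00: 32.0; 20.0: 57.4; 50.0: 77.3
- birch (time / min: product / %): 1.33: 12.5; 2.50: 20.8; 6.00: 35.6; 15.0: 44.5
- cedar (time / min: product / %): 12.0: 39.0; 25.0: 59.3; 30.0: 63.4; 50.0: 73.3

(each reading ± 0.5 percentage points)

- which one finishes higher in amount of product, in percent of the starting material charged ("neither" within 2 percentage points) (Thursday's / Wednesday's / neither)
- amount of product at the end, in percent of the starting material charged, Thursday's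
- amount of product at the end, in percent of the starting material charged, Wednesday's



The ledger runs on the starting material, the limiting reagent at 0.020 M against 0.0500 M of coupling partner. The catalyst can hold at most 0.500% of it, so two entries remain: product and unreacted. Let L be the natural logarithm of the charge over what is left. L grows at k·f, where f is the surviving share of catalyst and k the first-order constant of a fresh charge, while f decays at kd·f. Dividing one rate by the other removes time: L equals N times the dead share of catalyst, with N = k/kd, and the unreacted entry is e^(−L).

In the cedar run L is 0.899 at 25.0 min and 1.32 at 50.0 min. The second interval adds 0.469 of the first, and that is the surviving share, so kd reads 0.0303 /min at 80 °C. The larch run, with the coupling partner of the new flasks, reaches L = 1.48 at 50.0 min, where the surviving share is s squared, so N reads 1.90. The birch run ends at L = 0.589 and starts at k = 0.100 /min, which gives kd = 0.171 /min and N = 0.638 at 102 °C. Heat shortens N.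

Take ln N and ln kd as straight in temperature over this span. At 110 °C N = 0.429, Thursday's reach, the L its charge of catalyst delivers in its whole life. Its kd of 0.320 /min means a catalyst lifetime of 3.12 min, far shorter than 2.0 h, so Thursday's books close at 34.9% product. At 70 °C N = 3.12 and kd = 0.0138 /min, so this extrapolation estimates a surviving share of 0.191 for Wednesday's catalyst at the end, and L = 2.53 gives 92.0% product.

The forecast, made from the same runs with slightly different numbers, names Wednesday's, with 36% for Thursday's and 90% for Wednesday's, on the ground that “heat favours catalyst death”.

The flasks give 36.1% for Thursday's and 91.1% for Wednesday's, so Wednesday's finishes higher. Wednesday's flask holds 96.6% spent catalyst at 2.00 h, more than the 80.9% dead share of the estimate, so the closeness of its product figure is no check on the extrapolated kd.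

    starting material + free catalyst → catalyst intermediate A (k = 1100 /M/min, Ea = 51.0 kJ/mol)
    coupling partner + catalyst intermediate A → catalyst intermediate B (k = 390 /M/min, Ea = 48.0 kJ/mol)
    catalyst intermediate B → catalyst intermediate C (k = 21.0 /min, Ea = 96.0 kJ/mol)
    catalyst intermediate C → free catalyst + product (k = 1000 /min, Ea = 85.0 kJ/mol)
    free catalyst → spent catalyst (k = 0.0440 /min, Ea = 98.0 kJ/mol)
    (constants at 70 °C)

The neighbouring flask is Thursday's with 2.5 × 10⁻⁵ M of free catalyst, a quarter of the charge. Taking k in proportion to the charge and kd unchanged, its reach is 0.107, so the ledger closes at 10.1% product. That flask gives 10.6% product, with 89% of the starting material unreacted and spent catalyst at 100% after 2.00 h.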